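**Plan**

- Core numbering used throughout: C1 (CH–O of the tiglate), C2 (CH2), C3 (CH–O of the senecioate), C4 (CMe2), C5, C6 and C10 (cyclobutane CH; C6 next to C7), C7 (C=O), C8 (=CH), C9 (=C–Me), C11 (quaternary C–Me). Ring A is the cyclohexenone C5–C10; ring B is the seven-membered ring C1–C5/C10/C11.
- Cuts, in retrosynthetic order: O1–acyl; O3–acyl together with C1–H (Evans–Tishchenko on a C1 ketone); cyclobutane bond C6–C11; C9–C10; C10=C11 (ring-closing metathesis); C1–C11 and C2–C3 (acylations); C4–C5 (Ireland–Claisen).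
- Enabling feature: with C1 at the ketone level, C9 and C10 are the β-carbons of the two carbonyls C7=O and C1=O (a 1,6-dicarbonyl array across ring A). C6 and C11 are their α-carbons (a 1,4-dicarbonyl array across the cyclobutane). Both unions join carbons of like polarity, the first reductively, the second oxidatively.
- Forward order: acyclic C1–C10 chain, then ring B (a 2-methylcycloheptenone), then ring A by C9–C10 closure, then the cyclobutane by C6–C11 closure, then the two esters.
- Stereochemistry: C5 from (S)-but-3-en-2-ol by chirality transfer; C3 by catalyst-controlled hydrogenation; C10 from C5 (cis ring fusion); C6 and C11 forced by the cage; C1 from C3 by 1,3-anti hydride delivery.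

Key step: step 15

Remark: compounds 1, 2 and the Grignard solutions 15 and 20 are taken as catalogue items.

**Step 1**
Reactants: 1 (2S)-but-3-en-2-ol; 2 1-[(but-3-en-1-yloxy)methyl]-4-methoxybenzene
Product: 3 (2S,3E)-6-[(4-methoxybenzyl)oxy]hex-3-en-2-ol
Conditions: second-generation Grubbs catalyst (5 mol%), 2 (3 equiv), CH2Cl2, 40 °C
Reagents that add atoms: none
Why: Olefin cross-metathesis of a secondary allylic alcohol with an unhindered terminal olefin should be E-selective and leaves the carbinol stereocentre of 1 untouched.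

**Step 2**
Reactants: 3 (2S,3E)-6-[(4-methoxybenzyl)oxy]hex-3-en-2-ol; 4 2-methylpropanoyl chloride
Product: 5 (2S,3E)-6-[(4-methoxybenzyl)oxy]hex-3-en-2-yl 2-methylpropanoate
Conditions: Et3N, DMAP (cat.), CH2Cl2, 0 °C → rt
Reagents that add atoms: none
Why: DMAP-catalysed esterification of the secondary alcohol with an acid chloride, with no stereocentre affected.

**Step 3**
Reactants: 5 (2S,3E)-6-[(4-methoxybenzyl)oxy]hex-3-en-2-yl 2-methylpropanoate
Product: 8 (3R,4E)-3-{2-[(4-methoxybenzyl)oxy]ethyl}-2,2-dimethylhex-4-enoic acid, via ketene trimethylsilyl acetal 6 (not isolated), via trimethylsilyl ester 7 (not isolated)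
Conditions: LiN(i-Pr)2, THF, −78 °C; Me3SiCl, −78 → 50 °C; then 1 M HCl
Reagents that add atoms: none
Why: Ireland–Claisen rearrangement: the symmetrical ketene silyl acetal rearranges through a chair transition state with the carbinol methyl equatorial, so the C–O chirality is transferred suprafacially to the new C4–C5 bond (C5 R) and the propenyl group emerges E.

**Step 4**
Reactants: 8 (3R,4E)-3-{2-[(4-methoxybenzyl)oxy]ethyl}-2,2-dimethylhex-4-enoic acid; 9 ethyl acetate
Product: 11 ethyl (5R,6E)-5-{2-[(4-methoxybenzyl)oxy]ethyl}-4,4-dimethyl-3-oxooct-6-enoate, via acyl imidazolide 10 (not isolated)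
Conditions: 1,1′-carbonyldiimidazole, THF, rt; then LiCH2CO2Et (from 9 and LiN(SiMe3)2, 2.2 equiv), THF, −78 °C; aq. NH4Cl
Reagents that add atoms: none
Why: Crossed Claisen condensation of a non-enolisable acyl imidazolide with the lithium enolate of ethyl acetate should give the β-keto ester, the second equivalent of enolate deprotonating the product and preventing over-addition.

**Step 5**
Reactants: 11 ethyl (5R,6E)-5-{2-[(4-methoxybenzyl)oxy]ethyl}-4,4-dimethyl-3-oxooct-6-enoate
Product: 12 ethyl (3R,5R,6E)-3-hydroxy-5-{2-[(4-methoxybenzyl)oxy]ethyl}-4,4-dimethyloct-6-enoate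
Conditions: H2 (50 atm), RuCl2[(S)-BINAP] (1 mol%), EtOH, 50 °C
Reagents that add atoms: none
Why: Noyori asymmetric hydrogenation of a β-keto ester: the ester-chelated ketone is reduced under catalyst control (the usual facial sense; the descriptor reads 3R because the quaternary C4 outranks C2), and the isolated E-alkene and the benzyl-type ether should be inert.

**Step 6**
Reactants: 12 ethyl (3R,5R,6E)-3-hydroxy-5-{2-[(4-methoxybenzyl)oxy]ethyl}-4,4-dimethyloct-6-enoate
Product: 13 (3R,5R,6E)-3-hydroxy-N-methoxy-5-{2-[(4-methoxybenzyl)oxy]ethyl}-N,4,4-trimethyloct-6-enamide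
Conditions: MeNH(OMe)·HCl, i-PrMgCl, THF, −20 → 0 °C
Reagents that add atoms: N,O-dimethylhydroxylamine hydrochloride, CNOC.Cl
Why: Weinreb amide formation by aminolysis of the unhindered ethyl ester with the chloromagnesium amide.

**Step 7**
Reactants: 13 (3R,5R,6E)-3-hydroxy-N-methoxy-5-{2-[(4-methoxybenzyl)oxy]ethyl}-N,4,4-trimethyloct-6-enamide
Product: 14 (3R,5R,6E)-3-[(tert-butyldimethylsilyl)oxy]-N-methoxy-5-{2-[(4-methoxybenzyl)oxy]ethyl}-N,4,4-trimethyloct-6-enamide
Conditions: TBSOTf, 2,6-lutidine, CH2Cl2, 0 °C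
Reagents that add atoms: tert-butyldimethylsilyl trifluoromethanesulfonate, CC(C)(C)[Si](C)(C)OS(=O)(=O)C(F)(F)F
Why: Silyl ether formation with a silyl triflate protects the hindered O3 through the organometallic, oxidative and enolate steps.

**Step 8**
Reactants: 14 (3R,5R,6E)-3-[(tert-butyldimethylsilyl)oxy]-N-methoxy-5-{2-[(4-methoxybenzyl)oxy]ethyl}-N,4,4-trimethyloct-6-enamide; 15 (prop-1-en-2-yl)magnesium bromide
Product: 16 (5R,7R,8E)-5-[(tert-butyldimethylsilyl)oxy]-7-{2-[(4-methoxybenzyl)oxy]ethyl}-2,6,6-trimethyldeca-1,8-dien-3-one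
Conditions: 15 (1.5 equiv), THF, 0 °C; aq. NH4Cl
Reagents that add atoms: none
Why: Grignard addition to a Weinreb amide stops at the ketone because of the stable magnesium chelate, giving the isopropenyl ketone (C1–C11 bond).

**Step 9**
Reactants: 16 (5R,7R,8E)-5-[(tert-butyldimethylsilyl)oxy]-7-{2-[(4-methoxybenzyl)oxy]ethyl}-2,6,6-trimethyldeca-1,8-dien-3-one
Product: 17 (4R,6R)-6-[(tert-butyldimethylsilyl)oxy]-4-{2-[(4-methoxybenzyl)oxy]ethyl}-2,5,5-trimethylcyclohept-2-en-1-one
Conditions: second-generation Hoveyda–Grubbs catalyst (10 mol%), toluene, 80 °C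
Reagents that add atoms: none
Why: Ring-closing metathesis of the isopropenyl ketone with the propenyl group should close ring B as the 2-methylcyclohept-2-enone (C10=C11), driven by loss of propene.

**Step 10**
Reactants: 17 (4R,6R)-6-[(tert-butyldimethylsilyl)oxy]-4-{2-[(4-methoxybenzyl)oxy]ethyl}-2,5,5-trimethylcyclohept-2-en-1-one
Product: 18 (4R,6R)-6-[(tert-butyldimethylsilyl)oxy]-4-(2-hydroxyethyl)-2,5,5-trimethylcyclohept-2-en-1-one
Conditions: DDQ, CH2Cl2/pH 7 buffer, 0 °C
Reagents that add atoms: none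
Why: Oxidative cleavage of the 4-methoxybenzyl ether by DDQ (benzylic hydride abstraction, then hydrolysis) frees the primary alcohol while the silyl ether and enone are inert.

**Step 11**
Reactants: 18 (4R,6R)-6-[(tert-butyldimethylsilyl)oxy]-4-(2-hydroxyethyl)-2,5,5-trimethylcyclohept-2-en-1-one
Product: 19 (4R,6R)-6-[(tert-butyldimethylsilyl)oxy]-2,5,5-trimethyl-4-(2-oxoethyl)cyclohept-2-en-1-one
Conditions: Dess–Martin periodinane, NaHCO3, CH2Cl2, rt
Reagents that add atoms: none
Why: Dess–Martin oxidation converts the primary alcohol to the aldehyde under buffered, non-epimerising conditions.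

**Step 12**
Reactants: 19 (4R,6R)-6-[(tert-butyldimethylsilyl)oxy]-2,5,5-trimethyl-4-(2-oxoethyl)cyclohept-2-en-1-one; 20 (prop-1-yn-1-yl)magnesium bromide
Product: 21 (4R,6R)-6-[(tert-butyldimethylsilyl)oxy]-4-(2-hydroxypent-3-yn-1-yl)-2,5,5-trimethylcyclohept-2-en-1-one (both carbinol epimers)
Conditions: 20 (1.1 equiv), THF, −78 °C; aq. NH4Cl
Reagents that add atoms: none
Why: 1,2-Addition of an alkynyl Grignard reagent to the aldehyde should be far faster at −78 °C than addition to the conjugated ring ketone; the new carbinol centre is formed unselectively and is removed in step 13.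

**Step 13**
Reactants: 21 (4R,6R)-6-[(tert-butyldimethylsilyl)oxy]-4-(2-hydroxypent-3-yn-1-yl)-2,5,5-trimethylcyclohept-2-en-1-one
Product: 22 (4R,6R)-6-[(tert-butyldimethylsilyl)oxy]-2,5,5-trimethyl-4-(2-oxopent-3-yn-1-yl)cyclohept-2-en-1-one
Conditions: Dess–Martin periodinane, NaHCO3, CH2Cl2, 0 °C
Reagents that add atoms: none
Why: Dess–Martin oxidation of the propargylic alcohol gives the ynone.

**Step 14**
Reactants: 22 (4R,6R)-6-[(tert-butyldimethylsilyl)oxy]-2,5,5-trimethyl-4-(2-oxopent-3-yn-1-yl)cyclohept-2-en-1-one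
Product: 23 (4R,6R)-6-[(tert-butyldimethylsilyl)oxy]-4-[(3Z)-4-iodo-2-oxopent-3-en-1-yl]-2,5,5-trimethylcyclohept-2-en-1-one
Conditions: NaI, AcOH, rt
Reagents that add atoms: sodium iodide, [Na+].[I-]
Why: Conjugate hydroiodination of the ynone (iodide addition, then kinetic anti protonation) should give the Z β-iodoenone with iodine cis to the carbonyl group.

**Step 15**
Reactants: 23 (4R,6R)-6-[(tert-butyldimethylsilyl)oxy]-4-[(3Z)-4-iodo-2-oxopent-3-en-1-yl]-2,5,5-trimethylcyclohept-2-en-1-one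
Product: 24 (4aR,6R,9aR)-6-[(tert-butyldimethylsilyl)oxy]-1,5,5,9-tetramethyl-8-[(trimethylsilyl)oxy]-4,4a,5,6,7,9a-hexahydro-3H-benzo[7]annulen-3-one (cis-fused; core C3 R, C5 R, C10 R)
Conditions: NiCl2(dme) (10 mol%), neocuproine (10 mol%), Mn powder, Me3SiCl, DMF, rt
Reagents that add atoms: chlorotrimethylsilane, C[Si](C)(C)Cl
Why: Zerovalent nickel (from NiCl2(dme) and Mn) adds with Me3SiCl to the ring-B enone to give an η3-1-(silyloxy)allylnickel species, which reverses the polarity of the β-carbon C10; oxidative addition of the C9–I bond and C(sp2)–C(sp3) reductive elimination then join the two acceptor β-carbons C9 and C10, and Mn turns the nickel over. The closest known reaction type is the nickel-catalysed reductive conjugate addition of alkenyl halides to enones with chlorosilane trapping, used here in its ring-closing (reductive Heck-type) form. Ring A is closed in a 6-exo-trig mode, with C10 inside and C11 outside the new ring. The only new stereocentre, C10, is controlled by C5: the four-atom tether can deliver C9 only to the face of ring B that carries the C5–C6 bond, which gives the cis ring fusion. The step needs 1,4- over 1,2-addition and cyclisation over simple reduction of the C–I bond; the Z geometry of the iodoenone (C9 within reach of C10), silyl activation of the enone and the six-membered transition state should secure this. O-Silylation of the nickel enolate fixes the C1=C11 enol ether regiospecifically, which step 16 requires.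

**Step 16**
Reactants: 24 (4aR,6R,9aR)-6-[(tert-butyldimethylsilyl)oxy]-1,5,5,9-tetramethyl-8-[(trimethylsilyl)oxy]-4,4a,5,6,7,9a-hexahydro-3H-benzo[7]annulen-3-one
Product: 26 (1R,2R,5R,7S,8R)-5-[(tert-butyldimethylsilyl)oxy]-2,6,6,11-tetramethyltricyclo[5.4.0.0(2,8)]undec-10-ene-3,9-dione, via dilithium bis-enolate 25 (not isolated)
Conditions: LiN(i-Pr)2, THF, −78 °C; MeLi, −78 → 0 °C; FeCl3, DMF, −78 °C → rt
Reagents that add atoms: none
Why: Intramolecular oxidative coupling of a ketone bis-enolate with iron trichloride: the enone is deprotonated at C6 (kinetic α′ enolate), MeLi converts the silyl enol ether regiospecifically into the C11 enolate, and one-electron oxidation joins C6 to C11; the bond can only form on the concave face of the cis-fused bicycle, which fixes C6 and the quaternary C11.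

**Step 17**
Reactants: 26 (1R,2R,5R,7S,8R)-5-[(tert-butyldimethylsilyl)oxy]-2,6,6,11-tetramethyltricyclo[5.4.0.0(2,8)]undec-10-ene-3,9-dione
Product: 27 (1R,2R,5R,7S,8R)-5-hydroxy-2,6,6,11-tetramethyltricyclo[5.4.0.0(2,8)]undec-10-ene-3,9-dione
Conditions: HF·pyridine, pyridine, THF, 0 °C → rt
Reagents that add atoms: none
Why: Buffered fluoride desilylation removes the silyl ether without base, so the β-hydroxy ketone should not eliminate or undergo retro-aldol cleavage.

**Step 18**
Reactants: 27 (1R,2R,5R,7S,8R)-5-hydroxy-2,6,6,11-tetramethyltricyclo[5.4.0.0(2,8)]undec-10-ene-3,9-dione; 28 3-methylbut-2-enal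
Product: 30 (1R,2R,3R,5R,7S,8R)-3-hydroxy-2,6,6,11-tetramethyl-9-oxotricyclo[5.4.0.0(2,8)]undec-10-en-5-yl 3-methylbut-2-enoate, via mixed hemiacetal 29 (not isolated)
Conditions: 28 (5 equiv) premixed with SmI2 (0.3 equiv), THF; then 27, −10 °C
Reagents that add atoms: none
Why: Evans–Tishchenko reduction: the samarium-bound hemiacetal on O3 delivers its hydride intramolecularly to C1 from the face of O3, which sets the 1,3-anti carbinol (C1 R) and leaves the aldehyde carbon as the senecioate on O3; the C7 enone has no neighbouring hydroxyl and should not be reduced.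

**Step 19**
Reactants: 30 (1R,2R,3R,5R,7S,8R)-3-hydroxy-2,6,6,11-tetramethyl-9-oxotricyclo[5.4.0.0(2,8)]undec-10-en-5-yl 3-methylbut-2-enoate; 31 (2E)-2-methylbut-2-enoyl chloride
Product: 32 (1R,2R,3R,5R,7S,8R)-2,6,6,11-tetramethyl-5-[(3-methylbut-2-enoyl)oxy]-9-oxotricyclo[5.4.0.0(2,8)]undec-10-en-3-yl (2E)-2-methylbut-2-enoate (target)
Conditions: 31, DMAP, pyridine, CH2Cl2, 0 °C → rt
Reagents that add atoms: none
Why: DMAP-catalysed esterification of the remaining hindered secondary alcohol with the acid chloride installs the tiglate without touching any stereocentre.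

**Compound list**

1 | (2S)-but-3-en-2-ol | C[C@H](O)C=C | starting material
2 | 1-[(but-3-en-1-yloxy)methyl]-4-methoxybenzene | C=CCCOCc1ccc(OC)cc1 | starting material
3 | (2S,3E)-6-[(4-methoxybenzyl)oxy]hex-3-en-2-ol | C[C@H](O)/C=C/CCOCc1ccc(OC)cc1 | intermediate
4 | 2-methylpropanoyl chloride | CC(C)C(Cl)=O | starting material
5 | (2S,3E)-6-[(4-methoxybenzyl)oxy]hex-3-en-2-yl 2-methylpropanoate | CC(C)C(=O)O[C@@H](C)/C=C/CCOCc1ccc(OC)cc1 | intermediate
6 | ketene trimethylsilyl acetal of 5 | CC(C)=C(O[Si](C)(C)C)O[C@@H](C)/C=C/CCOCc1ccc(OC)cc1 | intermediate (not isolated)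
7 | trimethylsilyl (3R,4E)-3-{2-[(4-methoxybenzyl)oxy]ethyl}-2,2-dimethylhex-4-enoate | C/C=C/[C@@H](CCOCc1ccc(OC)cc1)C(C)(C)C(=O)O[Si](C)(C)C | intermediate (not isolated)
8 | (3R,4E)-3-{2-[(4-methoxybenzyl)oxy]ethyl}-2,2-dimethylhex-4-enoic acid | C/C=C/[C@@H](CCOCc1ccc(OC)cc1)C(C)(C)C(=O)O | intermediate
9 | ethyl acetate | CCOC(C)=O | starting material
10 | acyl imidazolide of 8 | C/C=C/[C@@H](CCOCc1ccc(OC)cc1)C(C)(C)C(=O)n1ccnc1 | intermediate (not isolated)
11 | ethyl (5R,6E)-5-{2-[(4-methoxybenzyl)oxy]ethyl}-4,4-dimethyl-3-oxooct-6-enoate | CCOC(=O)CC(=O)C(C)(C)[C@H](CCOCc1ccc(OC)cc1)/C=C/C | intermediate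
12 | ethyl (3R,5R,6E)-3-hydroxy-5-{2-[(4-methoxybenzyl)oxy]ethyl}-4,4-dimethyloct-6-enoate | CCOC(=O)C[C@@H](O)C(C)(C)[C@H](CCOCc1ccc(OC)cc1)/C=C/C | intermediate
13 | (3R,5R,6E)-3-hydroxy-N-methoxy-5-{2-[(4-methoxybenzyl)oxy]ethyl}-N,4,4-trimethyloct-6-enamide | CON(C)C(=O)C[C@@H](O)C(C)(C)[C@H](CCOCc1ccc(OC)cc1)/C=C/C | intermediate
14 | (3R,5R,6E)-3-[(tert-butyldimethylsilyl)oxy]-N-methoxy-5-{2-[(4-methoxybenzyl)oxy]ethyl}-N,4,4-trimethyloct-6-enamide | CON(C)C(=O)C[C@@H](O[Si](C)(C)C(C)(C)C)C(C)(C)[C@H](CCOCc1ccc(OC)cc1)/C=C/C | intermediate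
15 | (prop-1-en-2-yl)magnesium bromide | CC(=C)[Mg]Br | starting material
16 | (5R,7R,8E)-5-[(tert-butyldimethylsilyl)oxy]-7-{2-[(4-methoxybenzyl)oxy]ethyl}-2,6,6-trimethyldeca-1,8-dien-3-one | C=C(C)C(=O)C[C@@H](O[Si](C)(C)C(C)(C)C)C(C)(C)[C@H](CCOCc1ccc(OC)cc1)/C=C/C | intermediate
17 | (4R,6R)-6-[(tert-butyldimethylsilyl)oxy]-4-{2-[(4-methoxybenzyl)oxy]ethyl}-2,5,5-trimethylcyclohept-2-en-1-one | O=C1C[C@@H](O[Si](C)(C)C(C)(C)C)C(C)(C)[C@H](CCOCc2ccc(OC)cc2)C=C1C | intermediate
18 | (4R,6R)-6-[(tert-butyldimethylsilyl)oxy]-4-(2-hydroxyethyl)-2,5,5-trimethylcyclohept-2-en-1-one | O=C1C[C@@H](O[Si](C)(C)C(C)(C)C)C(C)(C)[C@H](CCO)C=C1C | intermediate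
19 | (4R,6R)-6-[(tert-butyldimethylsilyl)oxy]-2,5,5-trimethyl-4-(2-oxoethyl)cyclohept-2-en-1-one | O=C1C[C@@H](O[Si](C)(C)C(C)(C)C)C(C)(C)[C@H](CC=O)C=C1C | intermediate
20 | (prop-1-yn-1-yl)magnesium bromide | CC#C[Mg]Br | starting material
21 | (4R,6R)-6-[(tert-butyldimethylsilyl)oxy]-4-(2-hydroxypent-3-yn-1-yl)-2,5,5-trimethylcyclohept-2-en-1-one, carbinol epimers | O=C1C[C@@H](O[Si](C)(C)C(C)(C)C)C(C)(C)[C@H](CC(O)C#CC)C=C1C | intermediate
22 | (4R,6R)-6-[(tert-butyldimethylsilyl)oxy]-2,5,5-trimethyl-4-(2-oxopent-3-yn-1-yl)cyclohept-2-en-1-one | O=C1C[C@@H](O[Si](C)(C)C(C)(C)C)C(C)(C)[C@H](CC(=O)C#CC)C=C1C | intermediate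
23 | (4R,6R)-6-[(tert-butyldimethylsilyl)oxy]-4-[(3Z)-4-iodo-2-oxopent-3-en-1-yl]-2,5,5-trimethylcyclohept-2-en-1-one | O=C1C[C@@H](O[Si](C)(C)C(C)(C)C)C(C)(C)[C@H](CC(=O)/C=C(/C)I)C=C1C | intermediate
24 | (4aR,6R,9aR)-6-[(tert-butyldimethylsilyl)oxy]-1,5,5,9-tetramethyl-8-[(trimethylsilyl)oxy]-4,4a,5,6,7,9a-hexahydro-3H-benzo[7]annulen-3-one | CC1=C(O[Si](C)(C)C)C[C@@H](O[Si](C)(C)C(C)(C)C)C(C)(C)[C@@H]2CC(=O)C=C(C)[C@H]12 | intermediate
25 | dilithium bis-enolate of 24 (C6=C7–OLi and C11=C1–OLi; configuration as in 24) | CC1=C(O[Li])C[C@@H](O[Si](C)(C)C(C)(C)C)C(C)(C)[C@@H]2C=C(O[Li])C=C(C)[C@H]12 | intermediate (not isolated)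
26 | (1R,2R,5R,7S,8R)-5-[(tert-butyldimethylsilyl)oxy]-2,6,6,11-tetramethyltricyclo[5.4.0.0(2,8)]undec-10-ene-3,9-dione | O=C1C[C@@H](O[Si](C)(C)C(C)(C)C)C(C)(C)[C@@H]2[C@H]3C(=O)C=C(C)[C@@H]2[C@]31C | intermediate
27 | (1R,2R,5R,7S,8R)-5-hydroxy-2,6,6,11-tetramethyltricyclo[5.4.0.0(2,8)]undec-10-ene-3,9-dione | O=C1C[C@@H](O)C(C)(C)[C@@H]2[C@H]3C(=O)C=C(C)[C@@H]2[C@]31C | intermediate
28 | 3-methylbut-2-enal | CC(C)=CC=O | starting material
29 | mixed hemiacetal of 27 (O3) and 28 | O=C1C[C@@H](OC(O)C=C(C)C)C(C)(C)[C@@H]2[C@H]3C(=O)C=C(C)[C@@H]2[C@]31C | intermediate (not isolated)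
30 | (1R,2R,3R,5R,7S,8R)-3-hydroxy-2,6,6,11-tetramethyl-9-oxotricyclo[5.4.0.0(2,8)]undec-10-en-5-yl 3-methylbut-2-enoate | O[C@@H]1C[C@@H](OC(=O)C=C(C)C)C(C)(C)[C@@H]2[C@H]3C(=O)C=C(C)[C@@H]2[C@]31C | intermediate
31 | (2E)-2-methylbut-2-enoyl chloride | C/C=C(\C)C(Cl)=O | starting material
32 | (1R,2R,3R,5R,7S,8R)-2,6,6,11-tetramethyl-5-[(3-methylbut-2-enoyl)oxy]-9-oxotricyclo[5.4.0.0(2,8)]undec-10-en-3-yl (2E)-2-methylbut-2-enoate | C/C=C(\C)C(=O)O[C@@H]1C[C@@H](OC(=O)C=C(C)C)C(C)(C)[C@@H]2[C@H]3C(=O)C=C(C)[C@@H]2[C@]31C | target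

**Totals**

Total step count: 19. Longest linear sequence: 19 steps (from 1).

**Steps most likely to fail**

Step 16. The one-electron coupling may be outrun by intermolecular dimerisation or by proton transfer between the two enolate sites, so that the four-membered ring does not close. The fallback sets out from 24 and replaces the oxidative union by a polar alkylation. The C6 lithium enolate of 24 (LiN(i-Pr)2, −78 °C) is brominated with N-bromosuccinimide to the α′-bromo enone still carrying the trimethylsilyl enol ether F1. Anhydrous CsF in DMF then unmasks the C11 enolate, which should displace bromide in a 4-exo-tet C-alkylation; O-alkylation is excluded because O1 is trans to C10 across the enol double bond. The route is rejoined at 26.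

Step 15. Reduction of the C–I bond without ring closure, or intermolecular coupling, may prevail over the intramolecular conjugate addition. The fallback sets out from 23 and uses a stoichiometric organocopper reagent instead of nickel catalysis. Iodine–copper exchange with Li[Cu(CH2CMe2Ph)2] in THF at −78 °C should give the lithium alkenyl(2-methyl-2-phenylpropyl)cuprate F2. On addition of Me3SiCl its alkenyl group adds 1,4 to the ring-B enone across the same six-membered transition state, the enolate is silylated in situ, and the route is rejoined at 24.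

Step 18. With the α,β-unsaturated aldehyde, hydride transfer from the hindered hemiacetal may be slow, so that acyl migration between O3 and O1 or consumption of the aldehyde competes. The fallback sets out from 27 and separates the reduction from the introduction of the senecioate. Evans–Tishchenko reduction with acetaldehyde and catalytic SmI2 gives the 3-acetate 1-alcohol F3. Acylation with 31 and DMAP gives the 3-acetate 1-tiglate F4. K2CO3 in methanol at 0 °C should remove the acetate selectively, the conjugated α-branched tiglate being much slower to methanolyse, to give the 3-alcohol 1-tiglate F5. Yamaguchi esterification with 3-methylbut-2-enoic acid (2,4,6-trichlorobenzoyl chloride, Et3N, DMAP) returns the route at 32.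

**Further compounds**

F1 | step 16 | C6-bromo derivative of 24 (α′-bromo enone, trimethylsilyl enol ether intact, C6 epimers) | CC1=C(O[Si](C)(C)C)C[C@@H](O[Si](C)(C)C(C)(C)C)C(C)(C)[C@@H]2C(Br)C(=O)C=C(C)[C@H]12
F2 | step 15 | lithium alkenyl(2-methyl-2-phenylpropyl)cuprate derived from 23 (copper in place of iodine, Z) | O=C1C[C@@H](O[Si](C)(C)C(C)(C)C)C(C)(C)[C@H](CC(=O)/C=C(/C)[Cu-]CC(C)(C)c2ccccc2)C=C1C.[Li+]
F3 | step 18 | (1R,2R,3R,5R,7S,8R)-3-hydroxy-2,6,6,11-tetramethyl-9-oxotricyclo[5.4.0.0(2,8)]undec-10-en-5-yl acetate | O[C@@H]1C[C@@H](OC(C)=O)C(C)(C)[C@@H]2[C@H]3C(=O)C=C(C)[C@@H]2[C@]31C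
F4 | step 18 | (1R,2R,3R,5R,7S,8R)-5-acetoxy-2,6,6,11-tetramethyl-9-oxotricyclo[5.4.0.0(2,8)]undec-10-en-3-yl (2E)-2-methylbut-2-enoate | C/C=C(\C)C(=O)O[C@@H]1C[C@@H](OC(C)=O)C(C)(C)[C@@H]2[C@H]3C(=O)C=C(C)[C@@H]2[C@]31C
F5 | step 18 | (1R,2R,3R,5R,7S,8R)-5-hydroxy-2,6,6,11-tetramethyl-9-oxotricyclo[5.4.0.0(2,8)]undec-10-en-3-yl (2E)-2-methylbut-2-enoate | C/C=C(\C)C(=O)O[C@@H]1C[C@@H](O)C(C)(C)[C@@H]2[C@H]3C(=O)C=C(C)[C@@H]2[C@]31C
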